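## Retrosynthetic overview

1. The target is a (2S)-flavanone; the last two steps only strip auxiliaries: a C3 allyl ester carried as a temporary activating group (Pd-catalysed deallylation/decarboxylation) and the 7-O-MOM group.
2. Ring C (the pyranone) is closed last by a convergent [3+3] annulation that makes C3–C4 (Claisen-type C-acylation) and O1–C8a (intramolecular SNAr) in one flask. The partners are the dilithio dianion of an (S)-β-hydroxy ester (O1–C2–C3 with the B ring) and an allyl 2-fluorobenzoate (C4, C4a, C8a, ring A with the prenyl group already at C8).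
3. Enabling feature: in ring C the carbonyl carbon C4 and the ether oxygen O1 sit on adjacent ring-A carbons (C4a and C8a). An o-fluoroaroyl unit is therefore a 1,3-dielectrophile whose C8a–F is activated by the ortho C4 carbonyl, and O1–C2–C3 is a 1,3-dinucleophile once C3 carries the ester.
4. A-ring ester: 4-bromo-3-fluorophenol → MOM ether → lithiation between F and OMOM with prenylation → Br/Li exchange and allyl chloroformate. B-ring piece: 4'-hydroxyacetophenone + isoprene → 2,2-dimethylchroman ketone → allyl β-keto ester → asymmetric transfer hydrogenation, which sets C2.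
5. Ring order: the dihydropyran ring of the B-ring chroman first, the pyranone ring C last; both benzene rings are bought.

Key step: step 7

Remark on the chemistry: flavanone numbering (O1, C2, C3, C4, C4a, C5–C8, C8a) is used for the target and its precursors. Organolithium and enolate intermediates are written as simple monomeric salts. The bromofluorophenol, 4'-hydroxyacetophenone and all reagents are assumed to be catalogue chemicals.

## Route

Step 1
Reactants: 1 4-bromo-3-fluorophenol
Product: 2 1-bromo-2-fluoro-4-(methoxymethoxy)benzene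
Conditions: NaH, MOMCl, THF/DMF, 0 °C → rt
Reagents that add atoms: chloromethyl methyl ether, COCCl
Why: Williamson-type O-alkylation of the phenoxide gives a base-stable MOM ether that later directs the ortho-lithiation.

Step 2
Reactants: 2 1-bromo-2-fluoro-4-(methoxymethoxy)benzene
Product: 4 1-bromo-2-fluoro-4-(methoxymethoxy)-3-(3-methylbut-2-en-1-yl)benzene, via C3-aryllithium 3 (not isolated)
Conditions: LDA (1.1 equiv), THF, −78 °C; CuBr·SMe2 (10 mol %), prenyl bromide, −78 → −30 °C
Reagents that add atoms: 1-bromo-3-methylbut-2-ene (prenyl bromide), CC(C)=CCBr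
Why: Directed ortho-metalation removes the C–H flanked by F and OMOM, the most acidic one, without touching the bromide, and copper-catalysed allylic substitution at the unhindered CH2 terminus of prenyl bromide should give the linear prenyl arene.

Step 3
Reactants: 4 1-bromo-2-fluoro-4-(methoxymethoxy)-3-(3-methylbut-2-en-1-yl)benzene
Product: 6 allyl 2-fluoro-4-(methoxymethoxy)-3-(3-methylbut-2-en-1-yl)benzoate, via C1-aryllithium 5 (not isolated)
Conditions: n-BuLi (1.05 equiv), THF, −78 °C; cannulated into ClCO2allyl (2 equiv), THF, −78 °C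
Reagents that add atoms: allyl chloroformate, C=CCOC(=O)Cl
Why: Bromine–lithium exchange is faster than any deprotonation at −78 °C, the o-fluoroaryllithium is stable at that temperature, and inverse addition to excess chloroformate stops the acylation at the ester.

Step 4
Reactants: 7 1-(4-hydroxyphenyl)ethan-1-one (4'-hydroxyacetophenone)
Product: 9 1-(2,2-dimethyl-3,4-dihydro-2H-chromen-6-yl)ethan-1-one, via ortho-prenylphenol 8 (not isolated)
Conditions: isoprene, 85 % H3PO4, xylene, 30–35 °C
Reagents that add atoms: isoprene, C=CC(C)=C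
Why: Acid-catalysed Friedel–Crafts prenylation ortho to the hydroxyl (the para position is blocked by the acetyl group) is followed by Markovnikov hydroalkoxylation of the prenyl alkene through the tertiary cation, which closes the 2,2-dimethylchroman ring.

Step 5
Reactants: 9 1-(2,2-dimethyl-3,4-dihydro-2H-chromen-6-yl)ethan-1-one
Product: 11 allyl 3-(2,2-dimethyl-3,4-dihydro-2H-chromen-6-yl)-3-oxopropanoate, via sodium enolate 10 (not isolated)
Conditions: NaH (2.5 equiv), diallyl carbonate (2 equiv), THF, reflux; AcOH quench
Reagents that add atoms: diallyl carbonate, C=CCOC(=O)OCC=C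
Why: Crossed Claisen condensation of the methyl ketone enolate with a non-enolisable carbonate is driven to completion by irreversible deprotonation of the β-keto ester.

Step 6
Reactants: 11 allyl 3-(2,2-dimethyl-3,4-dihydro-2H-chromen-6-yl)-3-oxopropanoate
Product: 12 allyl (3S)-3-(2,2-dimethyl-3,4-dihydro-2H-chromen-6-yl)-3-hydroxypropanoate
Conditions: RuCl[(S,S)-TsDPEN](p-cymene) (1 mol %), HCO2H/Et3N (5:2), DMF, 30 °C
Reagents that add atoms: none
Why: Noyori–Ikariya asymmetric transfer hydrogenation of the aryl ketone, in which the (S,S)-catalyst is expected to deliver hydride to the Re face (CH/π contact between the aryl group and the η6-arene, as for acetophenones) and so to give the (S)-carbinol that becomes C2, while the outer-sphere mechanism leaves the allyl ester alkene untouched.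

Step 7
Reactants: 12 allyl (3S)-3-(2,2-dimethyl-3,4-dihydro-2H-chromen-6-yl)-3-hydroxypropanoate; 6 allyl 2-fluoro-4-(methoxymethoxy)-3-(3-methylbut-2-en-1-yl)benzoate
Product: 16 allyl (2S)-2-(2,2-dimethyl-3,4-dihydro-2H-chromen-6-yl)-7-(methoxymethoxy)-8-(3-methylbut-2-en-1-yl)-4-oxochromane-3-carboxylate, via dianion 13 (not isolated), via acyclic adduct 14 (not isolated), via lithium enolate 15 (not isolated)
Conditions: LDA (2.1 equiv), THF, −78 → −30 °C; LiHMDS (1.1 equiv), 6, −78 → −20 °C; DMPU, → 20 °C; AcOH, −20 °C
Reagents that add atoms: none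
Why: Proposed new method: LDA converts 12 into the chelated alkoxide–enolate dianion 13, whose enolate carbon C3 attacks the ester carbonyl of 6 (crossed Claisen acylation, C3–C4) while LiHMDS takes up the acidic C3–H of the adduct so that 13 is not consumed as a base; in the resulting dilithio species 14 the benzylic alkoxide O1 adds to C8a, which carries fluoride and is ortho to the new C4 carbonyl, and fluoride leaves the Meisenheimer adduct (SNAr, O1–C8a) to give the enolate 15, protonated to 16 on quench. The closest known chemistry is the one-pot C-acylation/SNAr route from 2-fluorobenzoyl electrophiles and enolates to flavones, chromone-3-carboxylates and 4-quinolones, together with C-functionalisation of β-oxido ester dianions (Fráter–Seebach type); new is the use of such a dianion so that a saturated, C2-stereodefined chroman-4-one results. Ring C closes in a 6-exo-trig addition–elimination at C8a, and because C4 is held as an enolate the arene is less activated than in a free ketone, which is why DMPU and warming to 20 °C are provided. No bond to C2 is formed or broken, so C2 should keep the S configuration from step 6, whereas C3 is created as an enolate carbon, is not controlled and is erased in step 8. The step needs C- rather than O-acylation (the enolate carbon of 13 is far more nucleophilic than the secondary lithium alkoxide held in the chelate), intramolecular rather than intermolecular fluoride displacement (six-membered transition state; the released lithium allyloxide meets only an enolate-deactivated ring and, being the alkoxide of both esters, cannot scramble them) and an intact C2–O1 bond (14 cannot undergo retro-aldol cleavage or dehydration because C3 is already an enolate, and the chelated enolate 15 is expected to be too stabilised to expel the aryloxide below 20 °C).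

Step 8
Reactants: 16 allyl (2S)-2-(2,2-dimethyl-3,4-dihydro-2H-chromen-6-yl)-7-(methoxymethoxy)-8-(3-methylbut-2-en-1-yl)-4-oxochromane-3-carboxylate
Product: 18 (2S)-2-(2,2-dimethyl-3,4-dihydro-2H-chromen-6-yl)-7-(methoxymethoxy)-8-(3-methylbut-2-en-1-yl)-2,3-dihydro-4H-chromen-4-one, via β-keto acid 17 (not isolated)
Conditions: Pd(PPh3)4 (5 mol %), HCO2H (3 equiv), Et3N (2.5 equiv), THF, 25 °C
Reagents that add atoms: none
Why: Tsuji deallylation–decarboxylation, in which Pd(0) ionises the allyl ester, formate reduces the π-allyl unit to propene and the β-keto acid loses CO2 through its cyclic enol-forming transition state in a formate buffer, so that C2 is not exposed to free base and the prenyl alkene and MOM ether stay inert.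

Step 9
Reactants: 18 (2S)-2-(2,2-dimethyl-3,4-dihydro-2H-chromen-6-yl)-7-(methoxymethoxy)-8-(3-methylbut-2-en-1-yl)-2,3-dihydro-4H-chromen-4-one
Product: 19 euchrenone a17, (2S)-2-(2,2-dimethyl-3,4-dihydro-2H-chromen-6-yl)-7-hydroxy-8-(3-methylbut-2-en-1-yl)-2,3-dihydro-4H-chromen-4-one
Conditions: 3 M aq. HCl/MeOH (1:5), 25–40 °C
Reagents that add atoms: none
Why: Acid-catalysed acetal exchange transfers the MOM group to methanol under the mild conditions customary for prenylated flavanones, which should neither cyclise the prenyl group onto the liberated 7-OH nor enolise or open ring C, so the (2S) centre is retained.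

## Compound list

1 | 4-bromo-3-fluorophenol | Oc1ccc(Br)c(F)c1 | starting material
2 | 1-bromo-2-fluoro-4-(methoxymethoxy)benzene | COCOc1ccc(Br)c(F)c1 | intermediate
3 | [3-bromo-2-fluoro-6-(methoxymethoxy)phenyl]lithium | COCOc1ccc(Br)c(F)c1[Li] | intermediate
4 | 1-bromo-2-fluoro-4-(methoxymethoxy)-3-(3-methylbut-2-en-1-yl)benzene | COCOc1ccc(Br)c(F)c1CC=C(C)C | intermediate
5 | [2-fluoro-4-(methoxymethoxy)-3-(3-methylbut-2-en-1-yl)phenyl]lithium | COCOc1ccc([Li])c(F)c1CC=C(C)C | intermediate
6 | allyl 2-fluoro-4-(methoxymethoxy)-3-(3-methylbut-2-en-1-yl)benzoate | C=CCOC(=O)c1ccc(OCOC)c(CC=C(C)C)c1F | intermediate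
7 | 1-(4-hydroxyphenyl)ethan-1-one (4'-hydroxyacetophenone) | CC(=O)c1ccc(O)cc1 | starting material
8 | 1-[4-hydroxy-3-(3-methylbut-2-en-1-yl)phenyl]ethan-1-one | CC(=O)c1ccc(O)c(CC=C(C)C)c1 | intermediate
9 | 1-(2,2-dimethyl-3,4-dihydro-2H-chromen-6-yl)ethan-1-one | CC(=O)c1ccc2c(c1)CCC(C)(C)O2 | intermediate
10 | sodium enolate of allyl 3-(2,2-dimethyl-3,4-dihydro-2H-chromen-6-yl)-3-oxopropanoate | [Na+].C=CCOC(=O)C=C([O-])c1ccc2c(c1)CCC(C)(C)O2 | intermediate
11 | allyl 3-(2,2-dimethyl-3,4-dihydro-2H-chromen-6-yl)-3-oxopropanoate | C=CCOC(=O)CC(=O)c1ccc2c(c1)CCC(C)(C)O2 | intermediate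
12 | allyl (3S)-3-(2,2-dimethyl-3,4-dihydro-2H-chromen-6-yl)-3-hydroxypropanoate | O[C@H](c1ccc2c(c1)CCC(C)(C)O2)CC(=O)OCC=C | intermediate
13 | dilithium alkoxide–ester enolate of 12 (carbinol configuration unchanged) | [Li+].[Li+].[O-][C@H](c1ccc2c(c1)CCC(C)(C)O2)C=C([O-])OCC=C | intermediate
14 | dilithium salt (benzylic alkoxide and β-keto ester enolate) of allyl 2-[2-fluoro-4-(methoxymethoxy)-3-(3-methylbut-2-en-1-yl)benzoyl]-3-(2,2-dimethyl-3,4-dihydro-2H-chromen-6-yl)-3-hydroxypropanoate (carbinol configuration as in 12) | [Li+].[Li+].[O-][C@H](c1ccc2c(c1)CCC(C)(C)O2)C(C(=O)OCC=C)=C([O-])c1ccc(OCOC)c(CC=C(C)C)c1F | intermediate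
15 | lithium (2R)-C3=C4 enolate of 16 | [Li+].CC(C)=CCc1c(OCOC)ccc2c1O[C@H](c1ccc3c(c1)CCC(C)(C)O3)C(C(=O)OCC=C)=C2[O-] | intermediate
16 | allyl (2S)-2-(2,2-dimethyl-3,4-dihydro-2H-chromen-6-yl)-7-(methoxymethoxy)-8-(3-methylbut-2-en-1-yl)-4-oxochromane-3-carboxylate (C3 epimers and enol tautomer interconvert; C3 left undefined) | CC(C)=CCc1c(OCOC)ccc2c1O[C@H](c1ccc3c(c1)CCC(C)(C)O3)C(C(=O)OCC=C)C2=O | intermediate
17 | (2S)-2-(2,2-dimethyl-3,4-dihydro-2H-chromen-6-yl)-7-(methoxymethoxy)-8-(3-methylbut-2-en-1-yl)-4-oxochromane-3-carboxylic acid (C3 undefined) | CC(C)=CCc1c(OCOC)ccc2c1O[C@H](c1ccc3c(c1)CCC(C)(C)O3)C(C(=O)O)C2=O | intermediate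
18 | (2S)-2-(2,2-dimethyl-3,4-dihydro-2H-chromen-6-yl)-7-(methoxymethoxy)-8-(3-methylbut-2-en-1-yl)-2,3-dihydro-4H-chromen-4-one | CC(C)=CCc1c(OCOC)ccc2c1O[C@H](c1ccc3c(c1)CCC(C)(C)O3)CC2=O | intermediate
19 | euchrenone a17, (2S)-2-(2,2-dimethyl-3,4-dihydro-2H-chromen-6-yl)-7-hydroxy-8-(3-methylbut-2-en-1-yl)-2,3-dihydro-4H-chromen-4-one | CC(C)=CCc1c(O)ccc2c1O[C@H](c1ccc3c(c1)CCC(C)(C)O3)CC2=O | target

## Step count and risks

Total steps: 9. Longest linear sequence: 6 steps (steps 4–9 from 7; equally steps 1–3 and 7–9 from 1).

Steps most likely to fail: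

1. Step 7 (proposed new method). Three processes could spoil it. The alkoxide of 13 may be acylated instead of the enolate carbon, and the O-acylated ester enolate would then lose the aroate by β-elimination. The ring closure may stall because the enolised aroyl group activates the C–F carbon only weakly. The product enolate may open reversibly at C2–O1, which would erode the configuration at C2. The fallback uses known reactions only, sets out from 12 and 4, and returns to the route at 18, bypassing steps 7 and 8. Alcohol 12 is silylated (TBSCl, imidazole, DMF) to allyl (3S)-3-[(tert-butyldimethylsilyl)oxy]-3-(2,2-dimethyl-3,4-dihydro-2H-chromen-6-yl)propanoate F1. This is converted with MeNH(OMe)·HCl/i-PrMgCl (THF, −20 °C) into the Weinreb amide (3S)-3-[(tert-butyldimethylsilyl)oxy]-3-(2,2-dimethyl-3,4-dihydro-2H-chromen-6-yl)-N-methoxy-N-methylpropanamide F2. The aryllithium 5, generated from 4 as in step 3, is added to F2 at −78 °C (Weinreb ketone synthesis, which forms C4–C4a instead of C3–C4) to give (3S)-3-[(tert-butyldimethylsilyl)oxy]-3-(2,2-dimethyl-3,4-dihydro-2H-chromen-6-yl)-1-[2-fluoro-4-(methoxymethoxy)-3-(3-methylbut-2-en-1-yl)phenyl]propan-1-one F3. TBAF (THF, −20 → 0 °C) then removes the silyl group, and the liberated alkoxide should close ring C by intramolecular SNAr on the non-enolised, fully activating ketone to give 18; the displaced fluoride carries the desilylation on.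

2. Step 4. The Friedel–Crafts alkylation of a phenol deactivated by the para-acetyl group may convert poorly, with isoprene oligomerising and some double alkylation. The fallback sets out from 7 and returns at 9. O-Alkylation of 7 with 3-chloro-3-methylbut-1-yne (K2CO3, KI, acetone, reflux) gives 1-{4-[(2-methylbut-3-yn-2-yl)oxy]phenyl}ethan-1-one F4. Heating (N,N-diethylaniline, 190 °C) triggers the aromatic propargyl Claisen rearrangement, 1,5-hydrogen shift and 6π-electrocyclisation to 1-(2,2-dimethyl-2H-chromen-6-yl)ethan-1-one F5. Hydrogenation (H2, 1 atm, Pd/C, EtOAc) saturates the chromene double bond to give 9.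

3. Step 2. The o-fluoroaryllithium may lose lithium fluoride (aryne formation) if it warms before capture, and the aryl metal may attack the γ-terminus of the prenyl electrophile and give the reverse-prenyl isomer. The fallback sets out from 2 and returns at 4. The aryllithium 3 is quenched at −78 °C with iodine to give 1-bromo-2-fluoro-3-iodo-4-(methoxymethoxy)benzene F6, so the lithium species is never warmed. The prenyl group is then introduced by a Stille coupling at the more reactive C–I bond with tributyl(3-methylbut-2-en-1-yl)stannane (Pd(PPh3)4, DMF, 60 °C), which transfers the linear prenyl group and leaves the C–Br bond for step 3, giving 4.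

## Further compounds

F1 | step 7 | allyl (3S)-3-[(tert-butyldimethylsilyl)oxy]-3-(2,2-dimethyl-3,4-dihydro-2H-chromen-6-yl)propanoate | CC(C)(C)[Si](C)(C)O[C@H](c1ccc2c(c1)CCC(C)(C)O2)CC(=O)OCC=C
F2 | step 7 | (3S)-3-[(tert-butyldimethylsilyl)oxy]-3-(2,2-dimethyl-3,4-dihydro-2H-chromen-6-yl)-N-methoxy-N-methylpropanamide | CC(C)(C)[Si](C)(C)O[C@H](c1ccc2c(c1)CCC(C)(C)O2)CC(=O)N(C)OC
F3 | step 7 | (3S)-3-[(tert-butyldimethylsilyl)oxy]-3-(2,2-dimethyl-3,4-dihydro-2H-chromen-6-yl)-1-[2-fluoro-4-(methoxymethoxy)-3-(3-methylbut-2-en-1-yl)phenyl]propan-1-one | CC(C)(C)[Si](C)(C)O[C@H](c1ccc2c(c1)CCC(C)(C)O2)CC(=O)c1ccc(OCOC)c(CC=C(C)C)c1F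
F4 | step 4 | 1-{4-[(2-methylbut-3-yn-2-yl)oxy]phenyl}ethan-1-one | CC(=O)c1ccc(OC(C)(C)C#C)cc1
F5 | step 4 | 1-(2,2-dimethyl-2H-chromen-6-yl)ethan-1-one | CC(=O)c1ccc2c(c1)C=CC(C)(C)O2
F6 | step 2 | 1-bromo-2-fluoro-3-iodo-4-(methoxymethoxy)benzene | COCOc1ccc(Br)c(F)c1I
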